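**Retrosynthetic overview**
- Last step: the C6–C7 bond, the ten-membered carbocycle and the cis-fused lactone are made together by a ring-closing allylboration of a 2-(methoxycarbonyl)allylboronate onto the C6 (Z)-enal. The acrylate β-carbon C7, normally an acceptor, acts as the donor towards the aldehyde carbon; lactonisation follows.
- The allylboronate comes from the C7 aldehyde (vinylalumination/acetylation, then Pd-catalysed borylation); the C8 methacrylate is installed by Mitsunobu inversion of the sugar-derived hydroxyl.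
- The furanone ring is formed first, by gold-catalysed 5-endo cyclisation of a C10-hydroxy C1-ynone.
- The C1–C2 bond comes from adding the acetylide of (Z)-3-methylpent-2-en-4-yn-1-ol (C2–C6, C15) to 2-C-methyl-D-ribono-1,4-lactone (C1, C7–C10, C14; supplies 9R and 10R).
- Ring order: furanone, then carbocycle and butyrolactone in one operation.

Assumption: the SMILES is read literally, i.e. (6S,7S,8S,9R,10R), 4Z, cis-fused 6,12-lactone. Germacrane numbering of the target is used for all intermediates (C1 ketone, C2=C3, C4=C5, C6–C10, C11–C13 lactone carbons, C14 = Me on C10, C15 = Me on C4).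

**Step 1**
Reactants: 1 2-C-methyl-D-ribono-1,4-lactone
Product: 2 2-C-methyl-3,5-bis-O-(triethylsilyl)-D-ribono-1,4-lactone
Conditions: TESCl (2.2 equiv), imidazole, DMF, 0 °C
Reagents that add atoms: chlorotriethylsilane, CC[Si](Cl)(CC)CC
Why: Imidazole-mediated silylation (silyl ether protection) takes the primary and secondary hydroxyls but not the hindered tertiary α-hydroxyl, which stays free for the later furanone closure; no stereocentre is touched.

**Step 2**
Reactants: 3 (Z)-3-methylpent-2-en-4-yn-1-ol
Product: 4 tert-butyldimethyl{[(2Z)-3-methylpent-2-en-4-yn-1-yl]oxy}silane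
Conditions: TBSCl, imidazole, CH2Cl2, 0 °C → rt
Reagents that add atoms: tert-butylchlorodimethylsilane, CC(C)(C)[Si](C)(C)Cl
Why: Standard silyl ether protection of the primary allylic alcohol, leaving the terminal alkyne free and the Z alkene unchanged.

**Step 3**
Reactants: 2 bis-TES lactone; 4 TBS enyne
Product: 6 1-C-alkynyl hemiketal (lactol; anomeric mixture), via lithium acetylide 5 (not isolated)
Conditions: 4 (2.5 equiv), n-BuLi (2.4 equiv), THF, −78 °C; then 2, −78 °C; AcOH
Reagents that add atoms: none
Why: Acetylide addition to a γ-lactone (one equivalent of 5 is spent on the tertiary hydroxyl) stops at the lithium lactolate at −78 °C, so protonation gives the 1-C-alkynyl hemiketal, the ring tautomer of the C1 ynone, with the new C1–C2 bond and the sugar stereocentres intact.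

**Step 4**
Reactants: 6 alkynyl hemiketal
Product: 8 furanone alcohol (8R,9R,10R), via hydroxy ynone 7 (not isolated)
Conditions: Ph3PAuNTf2 (2 mol %), PhMe, rt
Reagents that add atoms: none
Why: Gold-catalysed 5-endo-dig cycloisomerisation of an α′-hydroxy ynone: the hemiketal opens to ynone 7, cationic monovalent gold activates the alkyne and the tertiary C10 hydroxyl adds to C3 to form the 3(2H)-furanone, which frees the C8 hydroxyl; the silylated C9 oxygen cannot compete by 6-endo closure and C10 keeps its configuration.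

**Step 5**
Reactants: 8 furanone alcohol
Product: 9 C8 methacrylate (8S,9R,10R)
Conditions: methacrylic acid, PPh3, DIAD, BHT, PhMe, 0 °C → rt
Reagents that add atoms: methacrylic acid, C=C(C)C(=O)O
Why: Mitsunobu esterification: the only free hydroxyl is activated as an alkoxyphosphonium ion and displaced by methacrylate in an SN2 reaction, so C8 is inverted from the D-ribo (8R) to the required 8S configuration while the ester is installed.

**Step 6**
Reactants: 9 C8 methacrylate
Product: 10 C7 aldehyde (C8 unchanged in space; formally 8R because CHO now outranks C9)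
Conditions: (COCl)2, DMSO, CH2Cl2, −78 → −40 °C; Et3N, −78 → 0 °C
Reagents that add atoms: none
Why: Swern oxidation with in-situ desilylation: the chlorosulfonium reagent cleaves primary triethylsilyl ethers and oxidises them directly to aldehydes while secondary TES and primary TBS ethers survive, and the cold amine work-up avoids epimerisation of the α-acyloxy centre C8.

**Step 7**
Reactants: 10 C7 aldehyde
Product: 12 allylic acetate (C7 epimers), via aluminium alkoxide 11 (not isolated)
Conditions: i-Bu2AlH, NMO, THF, 0 °C; methyl propiolate; then 10, 0 °C → rt; then Ac2O, pyridine, DMAP, 0 °C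
Reagents that add atoms: methyl propiolate, C#CC(=O)OC; acetic anhydride, CC(=O)OC(C)=O
Why: Vinylalumination, a non-basic surrogate of the Morita–Baylis–Hillman reaction: 1,4-hydroalumination of methyl propiolate gives the α-(methoxycarbonyl)vinylalane, which adds only to the aldehyde, and the aluminium alkoxide is acetylated in the flask before the neighbouring methacrylate can migrate; the new C7 centre is formed as a mixture that is erased in step 8.

**Step 8**
Reactants: 12 allylic acetate
Product: 13 (E)-2-(methoxycarbonyl)allylboronate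
Conditions: B2pin2, Pd2(dba)3 (tris(dibenzylideneacetone)dipalladium, 2.5 mol %), DMSO, 40 °C
Reagents that add atoms: bis(pinacolato)diboron, CC1(C)OB(OC1(C)C)B1OC(C)(C)C(C)(C)O1
Why: Palladium-catalysed Miyaura-type allylic borylation: zerovalent palladium ionises the allylic acetate to a 2-(methoxycarbonyl)-π-allyl complex that transmetallates with B2pin2 and reductively eliminates at the CH2 terminus, giving the conjugated alkene in its more stable geometry (C8 trans to the ester, cis to CH2B) and converting the acrylate β-carbon C7 into a latent nucleophile; without a copper boryl species the methacrylate is not borylated.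

**Step 9**
Reactants: 13 allylboronate
Product: 14 C6,C9-diol allylboronate
Conditions: CSA (0.2 equiv), MeOH/CH2Cl2, 0 °C → rt
Reagents that add atoms: none
Why: Acid-catalysed methanolysis of silyl ethers removes the primary allylic TBS and the secondary TES groups, while the pinacol boronate, the esters and the furanone tolerate catalytic CSA at 0 °C.

**Step 10**
Reactants: 14 diol allylboronate
Product: 17 target CNP0252578.4, via enal boronate 15 (not isolated), via borate ester 16 (not isolated)
Conditions: MnO2, CH2Cl2, rt; filter; PhMe (1 mM), BHT, 90 °C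
Reagents that add atoms: none
Why: Proposed new method: MnO2 oxidises only the allylic C6 alcohol, and the resulting enal 15 then undergoes a ring-closing allylboration in which the acrylate β-carbon C7, normally an electrophile, is delivered as a nucleophile from the allylboronate to the electrophilic aldehyde carbon C6 through a six-membered chair transition state (B–O=C6···C7=C11–C13); because C8 is cis to CH2B it sits axial, so O6 and C8 emerge syn and the borate 16 lactonises to the cis-fused lactone, and allylic 1,3-strain holds H8 in the alkene plane so that the aldehyde enters anti to the bulky C9 branch, which gives 7S and hence 6S; the closest known reactions are the intermolecular synthesis of cis-α-methylene-γ-butyrolactones from 3-substituted 2-(alkoxycarbonyl)allylboronates and aldehydes and macrocyclising intramolecular allylborations.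

**Compound list**
1 | 2-C-methyl-D-ribono-1,4-lactone, (3R,4R,5R) | O=C1[C@](C)(O)[C@H](O)[C@@H](CO)O1 | starting material
2 | 2-C-methyl-3,5-bis-O-(triethylsilyl)-D-ribono-1,4-lactone | O=C1[C@](C)(O)[C@H](O[Si](CC)(CC)CC)[C@@H](CO[Si](CC)(CC)CC)O1 | intermediate
3 | (Z)-3-methylpent-2-en-4-yn-1-ol | C#C/C(C)=C\CO | starting material
4 | tert-butyldimethyl{[(2Z)-3-methylpent-2-en-4-yn-1-yl]oxy}silane | C#C/C(C)=C\CO[Si](C)(C)C(C)(C)C | intermediate
5 | lithium acetylide of 4 | [Li]C#C/C(C)=C\CO[Si](C)(C)C(C)(C)C | intermediate (not isolated)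
6 | 1-C-[(3Z)-5-(tert-butyldimethylsilyloxy)-3-methylpent-3-en-1-yn-1-yl]-2-C-methyl-3,5-bis-O-(triethylsilyl)-D-ribofuranose (hemiketal, anomeric mixture) | OC1(C#C/C(C)=C\CO[Si](C)(C)C(C)(C)C)[C@](C)(O)[C@H](O[Si](CC)(CC)CC)[C@@H](CO[Si](CC)(CC)CC)O1 | intermediate
7 | open-chain tautomer of 6: (4Z,8R,9R,10R) C1 ynone with C10-OH, C9-OTES, C8-OH, C7-OTES, C6-OTBS | CC[Si](CC)(CC)OC[C@@H](O)[C@@H](O[Si](CC)(CC)CC)[C@@](C)(O)C(=O)C#C/C(C)=C\CO[Si](C)(C)C(C)(C)C | intermediate (not isolated)
8 | (2R)-2-[(1R,2R)-2-hydroxy-1,3-bis(triethylsilyloxy)propyl]-2-methyl-5-[(2Z)-4-(tert-butyldimethylsilyloxy)but-2-en-2-yl]furan-3(2H)-one | CC[Si](CC)(CC)OC[C@@H](O)[C@@H](O[Si](CC)(CC)CC)[C@@]1(C)OC(/C(C)=C\CO[Si](C)(C)C(C)(C)C)=CC1=O | intermediate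
9 | C8 methacrylate of 8 with inverted C8 (8S,9R,10R) | CC[Si](CC)(CC)OC[C@H](OC(=O)C(C)=C)[C@@H](O[Si](CC)(CC)CC)[C@@]1(C)OC(/C(C)=C\CO[Si](C)(C)C(C)(C)C)=CC1=O | intermediate
10 | C7 aldehyde (C8 as in 9, formally 8R; 9R,10R) | O=C[C@H](OC(=O)C(C)=C)[C@@H](O[Si](CC)(CC)CC)[C@@]1(C)OC(/C(C)=C\CO[Si](C)(C)C(C)(C)C)=CC1=O | intermediate
11 | diisobutylaluminium alkoxide of the C7 carbinol (C7 epimers; 8S,9R,10R) | C=C(C(=O)OC)C(O[Al](CC(C)C)CC(C)C)[C@H](OC(=O)C(C)=C)[C@@H](O[Si](CC)(CC)CC)[C@@]1(C)OC(/C(C)=C\CO[Si](C)(C)C(C)(C)C)=CC1=O | intermediate (not isolated)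
12 | methyl 2-methylene-3-acetoxy ester, Morita–Baylis–Hillman-type acetate (C7 epimers; 8S,9R,10R) | C=C(C(=O)OC)C(OC(C)=O)[C@H](OC(=O)C(C)=C)[C@@H](O[Si](CC)(CC)CC)[C@@]1(C)OC(/C(C)=C\CO[Si](C)(C)C(C)(C)C)=CC1=O | intermediate
13 | methyl (2E)-2-[(pinacolboryl)methyl]alk-2-enoate: C13H2–Bpin, C7=C11 with C8 trans to CO2Me; (8S,9R,10R), C6-OTBS, C9-OTES | COC(=O)/C(CB1OC(C)(C)C(C)(C)O1)=C/[C@H](OC(=O)C(C)=C)[C@@H](O[Si](CC)(CC)CC)[C@@]1(C)OC(/C(C)=C\CO[Si](C)(C)C(C)(C)C)=CC1=O | intermediate
14 | desilylated allylboronate with free C6-OH and C9-OH (8S,9R,10R) | COC(=O)/C(CB1OC(C)(C)C(C)(C)O1)=C/[C@H](OC(=O)C(C)=C)[C@@H](O)[C@@]1(C)OC(/C(C)=C\CO)=CC1=O | intermediate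
15 | (4Z) C6 enal of 14 | COC(=O)/C(CB1OC(C)(C)C(C)(C)O1)=C/[C@H](OC(=O)C(C)=C)[C@@H](O)[C@@]1(C)OC(/C(C)=C\C=O)=CC1=O | intermediate (not isolated)
16 | ring-closed C6 pinacol borate with C11(=CH2)CO2Me on C7, (6S,7S,8S,9R,10R) | C=C(C)C(=O)O[C@H]1[C@@H](C(=C)C(=O)OC)[C@@H](OB2OC(C)(C)C(C)(C)O2)/C=C(/C)C2=CC(=O)[C@](C)(O2)[C@@H]1O | intermediate (not isolated)
17 | CNP0252578.4, (4Z,6S,7S,8S,9R,10R) | C=C(C)C(=O)O[C@H]1[C@H]2C(=C)C(=O)O[C@H]2/C=C(/C)C2=CC(=O)[C@](C)(O2)[C@@H]1O | target

**Totals**
Total step count: 10. Longest linear sequence: 9 steps (from 1 through steps 1 and 3–10, or from 3 through steps 2–10).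

**Steps most likely to fail, with fallbacks**

Step 10 (ring closure and the C6/C7 configuration). Closure of the strained bicycle may be slow, and the sense of attack at C7 rests on an acyclic model. The fallback leaves boron altogether; it sets out from acetate 12 and comes back at 17. MgBr2·OEt2 in THF converts 12 by SN2′ substitution into the (Z)-allylic bromide F1. CSA in MeOH at 0 °C removes both silyl groups to give the diol bromide F2, and MnO2 gives the enal bromide F3. CrCl2 in THF at high dilution (Nozaki–Hiyama allylation) then closes the ring through a reductively generated allylchromium species that adds through C7 and lactonises to 17. This path also by-passes step 8. The side reaction to watch is 1,4-elimination of the C8 carboxylate from the allylmetal.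

Step 5 (Mitsunobu at the hindered C8 hydroxyl, flanked by two silyloxy carbons). Elimination or incomplete inversion is possible. The fallback inverts by oxidation and reduction; it sets out from 8 and comes back at 9. Dess–Martin periodinane gives the C8 ketone F4. LiBH(s-Bu)3 at −78 °C reduces it under Felkin–Anh control (hydride anti to the C9 silyloxy group) to the 8,9-syn, C8-inverted alcohol F5. Methacrylic anhydride with DMAP then gives 9.

Step 4 (gold cyclisation starting from the hemiketal). The ring tautomer must open, a Meyer–Schuster-type path may compete, and the primary TES ether is acid-labile. The fallback traps the open form with an amine; it sets out from 6 and comes back at 8. Et2NH in EtOH adds in conjugate fashion to the ynone tautomer and gives the enaminone F6, a vinylogous amide that cannot re-close to a hemiketal. PPTS in CH2Cl2 then lets the C10 hydroxyl add to C3 with loss of the amine (addition–elimination) to give 8.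

**Further compounds**
F1 | step 10 | methyl (2Z)-2-(bromomethyl)alk-2-enoate analogue of 13 (C8 trans to CO2Me; silyl ethers in place) | COC(=O)/C(CBr)=C/[C@H](OC(=O)C(C)=C)[C@@H](O[Si](CC)(CC)CC)[C@@]1(C)OC(/C(C)=C\CO[Si](C)(C)C(C)(C)C)=CC1=O
F2 | step 10 | diol bromide (C6-OH, C9-OH free) | COC(=O)/C(CBr)=C/[C@H](OC(=O)C(C)=C)[C@@H](O)[C@@]1(C)OC(/C(C)=C\CO)=CC1=O
F3 | step 10 | enal bromide (C6 aldehyde, C9-OH free) | COC(=O)/C(CBr)=C/[C@H](OC(=O)C(C)=C)[C@@H](O)[C@@]1(C)OC(/C(C)=C\C=O)=CC1=O
F4 | step 5 | C8 ketone of 8 | CC[Si](CC)(CC)OCC(=O)[C@@H](O[Si](CC)(CC)CC)[C@@]1(C)OC(/C(C)=C\CO[Si](C)(C)C(C)(C)C)=CC1=O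
F5 | step 5 | C8-inverted alcohol (8S,9R,10R) | CC[Si](CC)(CC)OC[C@H](O)[C@@H](O[Si](CC)(CC)CC)[C@@]1(C)OC(/C(C)=C\CO[Si](C)(C)C(C)(C)C)=CC1=O
F6 | step 4 | (2E)-3-(diethylamino) enone from the open form of 6 (8R,9R,10R) | CC[Si](CC)(CC)OC[C@@H](O)[C@@H](O[Si](CC)(CC)CC)[C@@](C)(O)C(=O)/C=C(/N(CC)CC)\C(C)=C/CO[Si](C)(C)C(C)(C)C
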